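## The problem

1. Germacrane numbering is used throughout: C7 bears the isopropenyl group, C3 and C8 the angelates, C9 the acetate, and C10 and C4 the methyl groups. β means the face of the isopropenyl group in the flat drawing of the ring perimeter. Read this way, the SMILES is (1R,3S,4S,5S,7R,8S,9S,10R)-9β-acetoxy-3β,8β-diangeloyloxy-1β,10β:4α,5α-diepoxygermacr-11-ene.
2. The core is a cyclodecane in which seven of the ten ring atoms carry oxygen and eight are stereocentres. A direct ring closure would have to overcome medium-ring strain in a chain that is already fully decorated.
3. Both oxiranes are cis-fused to the ten-membered ring: C3 and C6 lie on the same side of the C4–C5 oxirane, and C2 and C9 on the same side of the C1–C10 oxirane. The parent diene is therefore Z,Z, and the usual routes to E,E-germacradienes do not apply.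
4. C7, C8 and C9 form a contiguous all-β triad that runs on into the β-oxirane (O9 erythro to O10), whereas O3 is threo to the α-oxirane. C7 can control C8 and C9, C9 can control C10/C1, and C3 and C4/C5 can control each other, but nothing local links the C3–C5 set to the C7–C10 set.
5. Three secondary oxygens must be told apart: angelate at C3 and C8, and acetate at C9 next to C8.
6. Several groups are fragile. The angelates isomerise to tiglates under nucleophilic or acidic catalysis, the two oxiranes cyclise transannularly with acid, the isopropenyl group must survive every oxidation, and C7 becomes epimerisable whenever C8 is a carbonyl.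
7. The enabling feature is that C3 and C8, the two carbons with the same ester, face each other as 1,6-partners across the ring. A C3–C8 bond would divide the cyclodecane into ring A (C3–C4–C5–C6–C7–C8) and ring B (C8–C9–C10–C1–C2–C3). These are two cyclohexanes that each hold one oxirane, which is possible only because both junctions are cis.
8. Ring A is then, atom for atom and with the right relative configuration at C4, C5 and C7, the 2,3-epoxide of carvone. Ring B is one isoprene unit bridging the carbonyl carbon and the α′ carbon of carvone. The ten-membered ring can thus be released by oxidative scission of a C3,C8-glycol (step 9).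

## Retrosynthesis

**19 ⇒ 16 + 17.** The two acyl–oxygen bonds at O3 and O8 are cut.
- Cutting the acetate instead would leave an 8-angelate next to a free 9-OH, which invites acyl shift, and would need a protecting group on O9. Cutting the two identical esters together needs none.
- 16 has ten carbons fewer and no Z-enoate.
- The forward reaction must acylate two hindered secondary alcohols without Z-to-E isomerisation, without acid and without moving the acetate.

**16 ⇒ 15.** The C3–H and C8–H bonds are cut, so both carbinols go back to ketones.
- This makes the two positions chemically alike and prepares the reconnection.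
- No neighbouring cut does this, since C9 must keep its own ester.
- 15 has two stereocentres fewer.
- The forward reaction must bring hydride to the outer face of both carbonyls in the same absolute sense. At both, the bulkier flank (C4, C9) and the slimmer flank (C2, C7) are arranged alike, so one oxazaborolidine catalyst can serve both.

**15 ⇒ 14 (key disconnection, a reconnection).** The carbonyl carbons C3 and C8 are joined to give the glycol 14 with a trans-decalin (cadinane-type) skeleton.
- Reconnecting C5–C10 or C4–C9 (the eudesmane-type decalins of classical fragmentations) would put an oxirane carbon at the ring fusion. A concerted decalin fragmentation can also deliver at most one cis junction, because the ring bonds at the two fusion atoms cannot both be axial.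
- Reconnecting C2–C7 would keep both oxiranes inside six-membered rings, but it ends at a CH2 and a CH with no handle for scission.
- Only C3–C8 ends at two oxygenated carbons, and these bear the same ester.
- 14 has the same atoms as 15, but the medium ring and its conformational ambiguity are gone. Every remaining stereocentre sits on a cyclohexane.
- The forward reaction must cleave exactly this glycol under buffered conditions.

**14 ⇒ 13 ⇒ 12.** The O9–acetyl bond is cut, then the two C–O bonds of the 1,10-oxirane.
- While the C3–C8 bond exists, O3 and O8 are tertiary and O9 is the only secondary hydroxyl. The acetate/angelate problem is therefore solved by the template without a protecting group.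
- Removing the 4,5-oxirane at this stage instead would create a second allylic alcohol (C3–OH) and a contest between two directed epoxidations.
- 12 has two stereocentres fewer.
- The forward epoxidation must be syn to the 9β-hydroxyl of a cyclohexenol and must spare the isopropenyl group.

**12 ⇒ 11 ⇒ 8 + 9.** Ring B is opened at C1=C10 (metathesis) and then at C2–C3 (carbonyl addition of 9).
- A six-membered ring closes easily and can only give the cis alkene. The same C1=C10 closure on an open chain would have to make a trisubstituted Z alkene in a ten-membered ring.
- 8 is monocyclic.
- The addition has to put the allyl arm where it can reach the C10 alkene. The configuration created at C3 is erased later.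

**8 ⇒ 6 ⇒ 5 ⇒ 2 + 3.** The C8–O bond (enolate hydroxylation) and the C8–C9 bond (aldol) are cut.
- C8 is the only enolisable position of 2, because C4 is quaternary, so both operations are regiochemically unambiguous.
- 3 brings C9, C10 and C14 with the alkene needed for ring closure.
- Only C9 has to be set correctly (9S, from the syn aldol on the α face). C8 is auxiliary.

**2 ⇒ 1.** The oxirane C–O bonds at C4 and C5 are cut. Nucleophilic epoxidation of 1 touches only the enone and places the oxygen trans to the isopropenyl group, which is the C4/C5/C7 relation of 19. The (S)-enantiomer of carvone corresponds to 7R in 19, since the CIP priorities change.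

## Roads not taken

**Alternative 1:** cut C7–C8 in an open chain (the most obvious plan).
- The acyclic Z,Z-chloro aldehyde A1 would be closed by an intramolecular Nozaki–Hiyama allylation (CrCl2, divalent chromium) to the cyclodecadienol A2. This forms the ring, C7, C8 and the isopropenyl group together.
- A1 needs two Z-trisubstituted allylic alcohol units built without any ring to enforce their geometry, and two separate asymmetric steps for C3 and C9.
- The closure is a medium-ring cyclisation at high dilution.
- The closed transition state of allylchromium additions favours the anti adduct, whereas C7/C8 of the target correspond to the syn adduct.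
- All four oxirane centres and the differentiation of three hydroxyls would then still have to be handled on a flexible ring.
- The chosen plan obtains ring, geometry and differentiation from one rigid template.

**Alternative 2:** break the same C3–C8 bond by an anionic oxy-Cope rearrangement.
- The divinyl carbinol A3, made from 1, would rearrange (KH, 18-crown-6) to the cyclodecadienone A4.
- This is also a four-carbon expansion of carvone. However, the chair transition state puts an E alkene at C8=C9, leaves C10 as an sp3 methine, and delivers oxygen only at C3.
- C8, C9 and the cis C1–C10 junction would all have to be reworked on the macrocycle.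
- In the chosen plan the inserted four carbons arrive with the right oxidation pattern.

**Alternative 3:** cut C8–C9 by a pinacol closure.
- The dialdehyde A5 would be coupled with SmI2 (divalent samarium) to the 8,9-diol A6, which forms the ring and two stereocentres at once.
- A5 contains a Z-enal that isomerises easily and whose ketyl is an allyl radical.
- The closure again makes a ten-membered ring from a chain.
- The two new secondary hydroxyls are neighbours of similar hindrance that must then receive different esters. This is exactly the problem the glycol template avoids.

Key step: step 9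

## Steps

**Step 1**
Reactants: 1 (S)-(+)-carvone
Product: 2 (1S,4S,6S)-1-methyl-4-(prop-1-en-2-yl)-7-oxabicyclo[4.1.0]heptan-2-one (carvone 4α,5α-epoxide; oxirane trans to the isopropenyl group)
Conditions: 30% aq. H2O2, NaOH (cat.), MeOH, 0 °C
Reagents that add atoms: hydrogen peroxide, OO
Why: Weitz–Scheffer nucleophilic epoxidation, in which only the enone alkene reacts and the isopropenyl group is untouched. Hydroperoxide adds axially to C5 anti to the C7 substituent, so the oxirane ends trans to the isopropenyl group (4S,5S), the relation found in 19.

**Step 2**
Reactants: 2 carvone 4α,5α-epoxide; 3 methacrolein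
Product: 5 syn-aldol (8S,9S): 2 bearing on the α face of C8 a (1S)-1-hydroxy-2-methylprop-2-enyl group (H8 β), via titanium enolate 4 (not isolated)
Conditions: LiN(iPr)2, THF, −78 °C; ClTi(OiPr)3, −78 to −40 °C; 3, −78 °C; then H2O
Reagents that add atoms: none
Why: Titanium aldol addition at C8, the only enolisable position because C4 is quaternary, with the aldehyde adding to the α face anti to the C7 isopropenyl group. Triisopropoxytitanium enolates of cyclic ketones are known to favour the syn adduct, which here is 9S; C8 is erased later, so only C9 counts.

**Step 3**
Reactants: 5 syn-aldol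
Product: 6 C9 triethylsilyl ether of 5
Conditions: Et3SiCl, imidazole, DMF, 0 °C
Reagents that add atoms: chlorotriethylsilane, CC[Si](Cl)(CC)CC
Why: Standard silylation of a secondary alcohol under conditions too mild for retro-aldol or dehydration. It blocks O9 so that C8 can be enolised again without retro-aldol cleavage, and no stereocentre is touched.

**Step 4**
Reactants: 6 silyl ether
Product: 8 8α-hydroxy ketone (OH on the α face of C8; the C9 side chain now on the β face), via potassium enolate 7 (not isolated)
Conditions: KN(SiMe3)2, THF, −78 °C; 2-(benzenesulfonyl)-3-phenyloxaziridine, −78 °C; AcOH quench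
Reagents that add atoms: 2-(benzenesulfonyl)-3-phenyloxaziridine, O=S(=O)(c1ccccc1)N1OC1c1ccccc1
Why: Davis enolate hydroxylation, with H8 axial and the only acidic C–H. The oxaziridine approaches the tetrasubstituted enolate from the α face because the β face carries the C7 isopropenyl and C4 methyl groups; the centre made at C8 is auxiliary and is deleted in step 9.

**Step 5**
Reactants: 8 8α-hydroxy ketone; 9 allylmagnesium bromide
Product: 11 seco-diene triol: ring A with 4α,5α-oxirane and 7β-isopropenyl; C3 (β-OH, α-allyl); C8 (α-OH, β-CH(OH)C(CH3)=CH2), via silyl ether 10 (not isolated)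
Conditions: 9 (3.5 equiv), THF, −78 °C; aq. work-up; Bu4NF, AcOH, THF, 0 °C
Reagents that add atoms: none
Why: Chelation-controlled Grignard 1,2-addition, then fluoride desilylation. The magnesium alkoxide of the equatorial 8α-OH ties up the C3 carbonyl and the axial C9 side chain blocks the β face, so allyl enters axially from the α face to give 3β-OH and a trans-glycol; C3 is also auxiliary.

**Step 6**
Reactants: 11 seco-diene triol
Product: 12 trans-fused bicyclic triol (cadinane skeleton): 4α,5α-epoxy-3β,8α,9β-trihydroxy-1(10)-ene with 7β-isopropenyl
Conditions: RuCl2(=CHPh)(PCy3)(H2IMes) (second-generation Grubbs catalyst, 5 mol %), 1,4-benzoquinone (10 mol %), CH2Cl2, reflux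
Reagents that add atoms: none
Why: Ring-closing olefin metathesis to a cyclohexene: the carbene forms at the monosubstituted allyl terminus and closes on the 1,1-disubstituted C10 alkene, which lies gauche to it in the diequatorial conformer. The isopropenyl group is trans-1,3 to the allyl arm and cannot be reached, and its pairing with the C10 alkene would need a tetrasubstituted cyclopentene. In a six-membered ring the new C1=C10 bond can only be cis, which fixes the geometry of the later 1,10-oxirane.

**Step 7**
Reactants: 12 bicyclic triol
Product: 13 1β,10β:4α,5α-diepoxy-3β,8α,9β-triol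
Conditions: VO(acac)2 (3 mol %), t-BuOOH (1.1 equiv), CH2Cl2, 0 °C
Reagents that add atoms: tert-butyl hydroperoxide, CC(C)(C)OO
Why: Hydroxyl-directed vanadium-catalysed epoxidation of a cyclohexenol, in which the pseudoaxial 9β-OH delivers oxygen to the β face and sets C1 (R) and C10 (S) cis to O9. The isopropenyl group is only homoallylic to a tertiary hydroxyl and reacts much more slowly.

**Step 8**
Reactants: 13 diepoxy triol
Product: 14 9β-acetate of 13 (free trans-3β,8α-glycol)
Conditions: Ac2O, pyridine, DMAP (cat.), CH2Cl2, 0 to 23 °C
Reagents that add atoms: acetic anhydride, CC(=O)OC(C)=O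
Why: Acylation of the only secondary hydroxyl, since O3 and O8 are tertiary and flanked by fully substituted carbons. The anti arrangement of O8 and O9 also prevents acetyl migration.

**Step 9**
Reactants: 14 glycol acetate
Product: 15 ten-membered diketone: 9β-acetoxy-1β,10β:4α,5α-diepoxygermacr-11-ene-3,8-dione
Conditions: Pb(OAc)4 (1.2 equiv), pyridine–CH2Cl2, 0 to 23 °C
Reagents that add atoms: none
Why: Criegee glycol fission: one tertiary hydroxyl displaces acetate on tetravalent lead, pyridine takes the proton of the other, and a two-electron collapse breaks the C3–C8 σ bond, forms both C=O groups and expels Pb(OAc)2. The closest known reaction type is the cleavage of decalin-9,10-diols, cis and trans alike, to cyclodecane-1,6-dione; the trans-diaxial glycol of 14 cannot form a cyclic plumbate but has the antiperiplanar O–C–C–O array that the open pathway uses. No ring is closed by bond formation: the bond shared by rings A and B is deleted and their common perimeter is released as the ten-membered ring, so neither dilution nor a strained cyclisation transition state is involved, and the syn-axial contact between the C7 isopropenyl and C9 acetoxy groups of 14 is relieved. No stereocentre is created; the auxiliary centres C3 and C8 disappear, and C1, C4, C5, C7, C9 and C10 keep the configurations set under cyclohexane control, since no bond to them is touched. The cis junctions C3–C4–C5–C6 and C2–C1–C10–C9, enforced while each oxirane sat in a six-membered ring, are carried over unchanged. The selectivity needed is that of one glycol over another: C8–OH has two oxygenated neighbours, and the acetate placed on O9 in step 8 leaves C3–OH as its only free partner. Oxiranes, ester and the 1,1-disubstituted alkene are inert to Pb(OAc)4 at this temperature, and pyridine buffers the acetic acid that would otherwise threaten the oxiranes and the enolisable positions C2, C7 and C9 of 15.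

**Step 10**
Reactants: 15 diketone
Product: 16 3β,8β-diol (3S,8S): 9β-acetoxy-1β,10β:4α,5α-diepoxygermacr-11-ene-3β,8β-diol
Conditions: (R)-Me-CBS [(R)-1-methyl-3,3-diphenyltetrahydro-1H,3H-pyrrolo[1,2-c][1,3,2]oxazaborole] (0.4 equiv), catecholborane (4 equiv), toluene, −78 to −40 °C; MeOH, pH 7 buffer
Reagents that add atoms: none
Why: Corey–Bakshi–Shibata reduction: at both carbonyls the larger flank (C4, a quaternary oxirane carbon; C9, acetoxy-bearing and next to quaternary C10) and the smaller flank (C2H2; C7H) stand in the same spatial sense, so the (R)-catalyst should give 3S and 8S together. The substrate bias is expected to be matched, because hydride can only come from the ring periphery, and the conformer with C3=O anti to the C4–O bond and with H7 and H9 turned towards each other across C8=O leads to the 3β- and 8β-alcohols. Catecholborane keeps the medium neutral, so there is no acetyl shift, no enolisation and no hydroboration of the isopropenyl group.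

**Step 11**
Reactants: 16 3β,8β-diol; 17 angelic acid
Product: 19 CNP0220329.1 (target), via mixed anhydride 18 (not isolated)
Conditions: 17 (4 equiv), 2,4,6-Cl3C6H2COCl, Et3N, toluene, 23 °C; then 16, 80 °C
Reagents that add atoms: none
Why: Mixed-anhydride (Yamaguchi-type) esterification run without a nucleophilic catalyst, in which each alcohol attacks the less hindered angeloyl carbonyl of 18. Leaving out DMAP and free alkoxide avoids the addition–elimination that turns angelate into tiglate and the O9-to-O8 acetyl shift, excess Et3N keeps the medium free of acid, and no stereocentre is touched.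

## Compound list

1 | (S)-(+)-carvone | C=C(C)[C@H]1CC=C(C)C(=O)C1 | starting material
2 | (1S,4S,6S)-carvone 4α,5α-epoxide | C=C(C)[C@H]1C[C@@H]2O[C@]2(C)C(=O)C1 | intermediate
3 | methacrolein | C=C(C)C=O | starting material
4 | triisopropoxytitanium enolate of 2 (C3–O–Ti, C3=C8) | C=C(C)[C@H]1C[C@@H]2O[C@]2(C)C(O[Ti](OC(C)C)(OC(C)C)OC(C)C)=C1 | intermediate
5 | syn-aldol (8S,9S) | C=C(C)[C@H]1C[C@@H]2O[C@]2(C)C(=O)[C@@H]1[C@H](O)C(C)=C | intermediate
6 | C9 triethylsilyl ether of 5 | C=C(C)[C@H]1C[C@@H]2O[C@]2(C)C(=O)[C@@H]1[C@H](O[Si](CC)(CC)CC)C(C)=C | intermediate
7 | potassium enolate of 6 | C=C(C)[C@H]1C[C@@H]2O[C@]2(C)C([O-])=C1[C@H](O[Si](CC)(CC)CC)C(C)=C.[K+] | intermediate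
8 | 8α-hydroxy ketone | C=C(C)[C@H]1C[C@@H]2O[C@]2(C)C(=O)[C@@]1(O)[C@H](O[Si](CC)(CC)CC)C(C)=C | intermediate
9 | allylmagnesium bromide | C=CC[Mg]Br | starting material
10 | 3α-allyl-3β,8α-diol, O9 triethylsilyl ether | C=C(C)[C@H]1C[C@@H]2O[C@]2(C)[C@](O)(CC=C)[C@@]1(O)[C@H](O[Si](CC)(CC)CC)C(C)=C | intermediate
11 | seco-diene triol | C=C(C)[C@H]1C[C@@H]2O[C@]2(C)[C@](O)(CC=C)[C@@]1(O)[C@H](O)C(C)=C | intermediate
12 | trans-fused bicyclic triol, 1(10)-ene | C=C(C)[C@H]1C[C@@H]2O[C@]2(C)[C@]3(O)CC=C(C)[C@@H](O)[C@@]13O | intermediate
13 | 1β,10β:4α,5α-diepoxy-3β,8α,9β-triol | C=C(C)[C@H]1C[C@@H]2O[C@]2(C)[C@]3(O)C[C@H]4O[C@@]4(C)[C@@H](O)[C@@]13O | intermediate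
14 | 9β-acetate of 13 | C=C(C)[C@H]1C[C@@H]2O[C@]2(C)[C@]3(O)C[C@H]4O[C@@]4(C)[C@@H](OC(C)=O)[C@@]13O | intermediate
15 | 9β-acetoxy-1β,10β:4α,5α-diepoxygermacr-11-ene-3,8-dione | C=C(C)[C@H]1C[C@@H]2O[C@]2(C)C(=O)C[C@H]2O[C@@]2(C)[C@@H](OC(C)=O)C1=O | intermediate
16 | 3β,8β-diol | C=C(C)[C@H]1C[C@@H]2O[C@]2(C)[C@@H](O)C[C@H]2O[C@@]2(C)[C@@H](OC(C)=O)[C@H]1O | intermediate
17 | angelic acid ((Z)-2-methylbut-2-enoic acid) | C/C=C(/C)C(=O)O | starting material
18 | angelic 2,4,6-trichlorobenzoic anhydride | C/C=C(/C)C(=O)OC(=O)c1c(Cl)cc(Cl)cc1Cl | intermediate
19 | CNP0220329.1 | C=C(C)[C@H]1C[C@@H]2O[C@]2(C)[C@@H](OC(=O)/C(C)=C\C)C[C@H]2O[C@@]2(C)[C@@H](OC(C)=O)[C@H]1OC(=O)/C(C)=C\C | target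

**Total steps:** 11. **Longest linear sequence:** 11 steps (1 to 19); 3, 9 and 17 are bought.

## Least certain steps

**Step 9 (key step).**
- *Risk:* Ligand exchange at two hindered tertiary hydroxyls of a trans-diaxial glycol may be slow. Long exposure could then let acetic acid open an oxirane, or let the product enolise. Enolisation would cause epimerisation at C7, β-opening of the 1,10-oxirane from C9, or transannular aldol addition.
- *Fallback:* This leaves two-electron chemistry. Starting from 14, hypoiodite formation with PhI(OAc)2 and I2 under visible light generates the C3 alkoxy radical. Its β-scission of C3–C8 is favoured over C3–C2 and C3–C4, because it gives an α-hydroxyalkyl radical and opens the strained decalin. Oxidation of that radical leads directly back to 15. This path needs neither a cyclic ester nor a particular O–C–C–O angle, and it makes no compound outside the list (F0).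

**Step 10.**
- *Risk:* Facial selectivity at C3 may be poor. The intrinsic erythro preference of α,β-epoxy ketones opposes the catalyst whenever the carbonyl turns syn to the oxirane oxygen. The large/small discrimination at C8 may also be weak.
- *Fallback:* This accepts the intrinsic bias and corrects it by substitution.
  - Starting from 15, chelation-controlled reduction with Zn(BH4)2 (Et2O, −78 °C) should give the 3-epi diol F1 (3α-OH, 8β-OH).
  - A Mitsunobu esterification with 17 (PPh3, DIAD, toluene) should engage the less hindered C3 carbinol, which has a CH2 on one side. It should install the angelate with inversion, giving the 3β-monoangelate F2.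
  - Acylation of the remaining 8β-OH under the conditions of step 11 returns to the route at 19.

**Step 2.**
- *Risk:* Simple diastereoselection at C9 (syn versus anti) may be poor, because closed and open transition states lie close together for a hindered cyclic enolate and an enal.
- *Fallback:* This makes C9 stereoconvergent on the template. Starting from 12, carried forward with whatever C9 composition steps 2 to 6 deliver, Dess–Martin periodinane oxidises the only secondary alcohol to the ring-B enone F3. 1,2-Reduction with NaBH4 and CeCl3·7H2O (MeOH, −78 °C) should come from the α face, because the β face of C9 is covered by the axial C7 isopropenyl group. This returns 12.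

**Step 11.**
- *Risk:* During a slow acylation at 80 °C the angeloyl group may isomerise from Z to E, the acetyl group may migrate from O9 to O8, or an oxirane may open.
- *Fallback:* This builds the Z-enoate on the ester instead of transferring it. Starting from 16, coupling with 2-[bis(2,2,2-trifluoroethoxy)phosphoryl]propanoic acid (DCC, DMAP, CH2Cl2, 0 °C) gives the bis(phosphonopropanoate) F4. A double Still–Gennari olefination (KN(SiMe3)2, 18-crown-6, THF, −78 °C, then acetaldehyde) should form both Z-2-methylbut-2-enoates at low temperature and return to the route at 19.

## Further compounds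

F0 | step 9 | none | none
F1 | step 10 | 3-epi diol (3α-OH, 8β-OH) | C=C(C)[C@H]1C[C@@H]2O[C@]2(C)[C@H](O)C[C@H]2O[C@@]2(C)[C@@H](OC(C)=O)[C@H]1O
F2 | step 10 | 3β-monoangelate, 8β-ol | C=C(C)[C@H]1C[C@@H]2O[C@]2(C)[C@@H](OC(=O)/C(C)=C\C)C[C@H]2O[C@@]2(C)[C@@H](OC(C)=O)[C@H]1O
F3 | step 2 | ring-B enone (9-oxo derivative of 12) | C=C(C)[C@H]1C[C@@H]2O[C@]2(C)[C@]3(O)CC=C(C)C(=O)[C@@]13O
F4 | step 11 | 3,8-bis{2-[bis(2,2,2-trifluoroethoxy)phosphoryl]propanoate} of 16 | C=C(C)[C@H]1C[C@@H]2O[C@]2(C)[C@@H](OC(=O)C(C)P(=O)(OCC(F)(F)F)OCC(F)(F)F)C[C@H]2O[C@@]2(C)[C@@H](OC(C)=O)[C@H]1OC(=O)C(C)P(=O)(OCC(F)(F)F)OCC(F)(F)F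
A1 | alternative 1 | Z,Z-chloro aldehyde (chain open at C7/C8, O3 and O9 as TBS ethers) | O=C[C@H](O[Si](C)(C)C(C)(C)C)/C(C)=C\C[C@H](O[Si](C)(C)C(C)(C)C)/C(C)=C\C/C=C(\C)CCl
A2 | alternative 1 | (1(10)Z,4Z)-germacra-1(10),4,11-trien-8β-ol, 3β,9β-bis-TBS ether | C=C(C)[C@H]1C/C=C(/C)[C@@H](O[Si](C)(C)C(C)(C)C)C/C=C(/C)[C@@H](O[Si](C)(C)C(C)(C)C)[C@H]1O
A3 | alternative 2 | 3β-vinyl-8α-[(E)-prop-1-enyl] carbinol derived from carvone | C=C(C)[C@H]1CC=C(C)[C@@](O)(C=C)[C@@H]1/C=C/C
A4 | alternative 2 | (4Z,8E)-germacra-4,8,11-trien-3-one | C=C(C)[C@H]1C/C=C(/C)C(=O)CC[C@H](C)/C=C/1
A5 | alternative 3 | Z,Z-dialdehyde (chain open at C8/C9, O3 as TBS ether) | O=C/C(C)=C\C[C@H](O[Si](C)(C)C(C)(C)C)/C(C)=C\C[C@@H](C=O)C(C)=C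
A6 | alternative 3 | (1(10)Z,4Z)-germacratriene-8β,9β-diol, 3β-TBS ether | C=C(C)[C@H]1C/C=C(/C)[C@@H](O[Si](C)(C)C(C)(C)C)C/C=C(/C)[C@@H](O)[C@H]1O
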